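**Retrosynthetic overview**
1. Last bond: the C2–diene bond of the left half, made by adding the right-hand dienyl trifluoroborate 29 to the oxocarbenium ion from lactol acetate 16 (trans to the C3 methyl); both tropolone methyl ethers are cleaved afterwards.
2. The route rests on the left dihydropyran ring O1–C2–C3–C4–C4a–C9a: C4a is the nucleophilic carbon between C9a–OH and C5–Me of a doubly vinylogous acid (HO–C9a=C4a–C5=C6–C7=O of the tropone), and C4–C3(Me)–C2 is methacrolein, so the ring is a conjugate adduct closed as a lactol (C4a–C4 and O1–C2 in step 7, C3 by catalyst-controlled protonation).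
3. Donor 11 (tropone numbering: C1=O, C2–OMe, C4–OH, C6–Me, C7–Br; its C5 becomes C4a): [5+2] cycloaddition of the oxidopyrylium from pyromeconic acid with tert-butyl but-2-ynoate, SmI2 opening of the oxygen bridge, oxidation; the C5 ester steers bromination to C7 and is then lost, so the second nucleophilic terminus is blocked.
4. Right half: reductive alkylation of 11 at C5 with the (S)-butanetriol-derived aldehyde 18, Mitsunobu closure of O1'–C2' with inversion, then Wittig and Takai–Utimoto homologation to the dienyl borate.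
5. Ring order: tropone rings (via oxabicycle 5), left pyran (step 7), right pyran (step 14), union (step 19).

Key step: step 7

Assumption: the (S)-configured diamine of step 7 is taken to give the 3R series (the sense of the enamine protonation is untested for this donor; the (R)-diamine is used if it proves opposite), and tert-butyl but-2-ynoate (3) is taken as a catalogue compound.

Step 1
Reactants: 1 3-hydroxy-4H-pyran-4-one (pyromeconic acid)
Product: 2 3-hydroxy-4-methoxypyrylium trifluoromethanesulfonate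
Conditions: MeOTf (1.05 equiv), CH2Cl2, 40 °C
Reagents that add atoms: methyl trifluoromethanesulfonate, COS(=O)(=O)C(F)(F)F
Why: γ-Pyranones are O-methylated at the carbonyl oxygen by hard methylating agents to give aromatic hydroxypyrylium salts, which fixes the later C8 methyl ether regiospecifically and prepares the oxidopyrylium.

Step 2
Reactants: 2 3-hydroxy-4-methoxypyrylium trifluoromethanesulfonate; 3 tert-butyl but-2-ynoate
Product: 5 tert-butyl 3-methoxy-7-methyl-2-oxo-8-oxabicyclo[3.2.1]octa-3,6-diene-6-carboxylate (racemic), via oxidopyrylium ylide 4 (not isolated)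
Conditions: PhNMe2 (1.2 equiv), 3 (5 equiv), CHCl3, 100 °C (sealed tube, microwave)
Reagents that add atoms: none
Why: Deprotonation of 2 gives ylide 4, whose [5+2] dipolar cycloaddition with the ynoate should join its enolate-like terminus (next to the oxido carbon) to the methyl-bearing β-carbon of 3 and its oxocarbenium-like terminus to the ester-bearing carbon, so that bicycle C2, C3 (OMe), C5 (bridge oxygen) and C7 (methyl) become tropone C1, C2, C4 and C6.

Step 3
Reactants: 5 tert-butyl 3-methoxy-7-methyl-2-oxo-8-oxabicyclo[3.2.1]octa-3,6-diene-6-carboxylate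
Product: 6 tert-butyl 7-hydroxy-5-methoxy-2-methyl-4-oxocyclohepta-1,5-diene-1-carboxylate (racemic)
Conditions: SmI2 (2.5 equiv), THF/MeOH, −78 °C
Reagents that add atoms: none
Why: SmI2 reduces the ketone (or the enoate) to a radical anion that expels the bridge oxygen from C1, the position α to the ketone and γ to the ester (reductive cleavage of an α-alkoxy ketone), so the oxygen stays on C5 as a hydroxyl; the carbinol centre is racemic and disappears in step 4.

Step 4
Reactants: 6 tert-butyl 7-hydroxy-5-methoxy-2-methyl-4-oxocyclohepta-1,5-diene-1-carboxylate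
Product: 8 tert-butyl 4-hydroxy-2-methoxy-6-methyltropone-5-carboxylate (tropone numbering: C1 is the carbonyl carbon), via diketone tautomer 7 (not isolated)
Conditions: IBX, DMSO, rt (crude 6 used at once)
Reagents that add atoms: none
Why: IBX oxidation of the doubly allylic alcohol gives dienedione 7, which should enolise at its doubly activated CH2 to the aromatic hydroxytropone 8 (alcohol oxidation, then tautomerisation); immediate use of 6 avoids its dehydration.

Step 5
Reactants: 8 tert-butyl 4-hydroxy-2-methoxy-6-methyltropone-5-carboxylate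
Product: 9 tert-butyl 7-bromo-4-hydroxy-2-methoxy-6-methyltropone-5-carboxylate
Conditions: NBS (1.0 equiv), MeCN, 0 °C
Reagents that add atoms: N-bromosuccinimide, O=C1CCC(=O)N1Br
Why: Electrophilic bromination of the vinylogous acid (O4–C4=C5–C6=C7–C1=O) can only end at C7, because the other terminus C5 carries the ester and attack there cannot be followed by re-aromatisation, and C3 is not a terminus of this system.

Step 6
Reactants: 9 tert-butyl 7-bromo-4-hydroxy-2-methoxy-6-methyltropone-5-carboxylate
Product: 11 7-bromo-4-hydroxy-2-methoxy-6-methyltropone, via carboxylic acid 10 (not isolated)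
Conditions: TFA/CH2Cl2, 0 °C → rt; evaporate; then dioxane, 80 °C (−CO2)
Reagents that add atoms: none
Why: Acidolysis of the tert-butyl ester gives a vinylogous β-keto acid that should lose CO2 on warming by ipso-protonation at the electron-rich C5 (protodecarboxylation), while the methyl ether and the bromide are inert to anhydrous acid.

Step 7
Reactants: 11 7-bromo-4-hydroxy-2-methoxy-6-methyltropone; 12 methacrolein
Product: 14 (3R)-6-bromo-2-hydroxy-8-methoxy-3,5-dimethyl-3,4-dihydrocyclohepta[b]pyran-7(2H)-one (lactol; both C2 epimers), via Michael aldehyde 13 (not isolated)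
Conditions: 12 (3 equiv), (S)-N1,N1-diethyl-3,3-dimethylbutane-1,2-diamine (20 mol%), TfOH (20 mol%), CHCl3, 0 °C
Reagents that add atoms: none
Why: Proposed new method: the chiral primary amine condenses with 12 to an iminium ion, the anion of 11 adds through C5 to its β-carbon (C4a–C4 bond), the resulting enamine is protonated at C3 on one face by the catalyst's pendant ammonium group, and after hydrolysis the C9a hydroxyl closes on the aldehyde (O1–C2) in a 6-exo-trig hemiacetalisation; the closest known reactions are primary-amine-catalysed conjugate addition/enantioselective protonation of α-substituted acroleins and the Michael–hemiacetalisation of cyclic 1,3-diones and 4-hydroxycoumarins with enals, a hydroxytropone donor being new. The only new stereocentre, C3, is set by catalyst-controlled enamine protonation, and C2 stays a lactol mixture that is fixed in step 19. Three selectivities are needed: C- over O-attack, which the soft iminium acceptor and the reversibility of O-attack favour; C5 over C7, which the C7 bromine secures because attack there cannot be followed by re-aromatisation and reverts; and C5 over C3, which holds because C3 is not a terminus of the vinylogous acid. Ring closure is possible only through the C4 oxygen, the one next to C5. Hemiacetal formation removes the free aldehyde and so protects C3 from enamine-mediated epimerisation.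

Step 8
Reactants: 14 (3R)-6-bromo-2-hydroxy-8-methoxy-3,5-dimethyl-3,4-dihydrocyclohepta[b]pyran-7(2H)-one
Product: 15 (3R)-2-hydroxy-8-methoxy-3,5-dimethyl-3,4-dihydrocyclohepta[b]pyran-7(2H)-one (lactol; both C2 epimers)
Conditions: H2 (1 atm, stopped after 1 equiv), 5% Pd/C, Et3N, EtOAc, rt
Reagents that add atoms: none
Why: Hydrogenolysis of the C–Br bond of a 2-bromotropone over palladium on carbon with a base is the classical debromination of bromotropolones and should leave the lactol and C3 untouched.

Step 9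
Reactants: 15 (3R)-2-hydroxy-8-methoxy-3,5-dimethyl-3,4-dihydrocyclohepta[b]pyran-7(2H)-one
Product: 16 (3R)-8-methoxy-3,5-dimethyl-7-oxo-2,3,4,7-tetrahydrocyclohepta[b]pyran-2-yl acetate (both C2 epimers)
Conditions: Ac2O, pyridine, DMAP (cat.), CH2Cl2, 0 °C
Reagents that add atoms: acetic anhydride, CC(=O)OC(C)=O
Why: Acetylation of the anomeric hydroxyl gives the lactol acetate as oxocarbenium precursor; both anomers converge in step 19.

Step 10
Reactants: 17 (S)-2-(2,2-dimethyl-1,3-dioxolan-4-yl)ethanol
Product: 18 (S)-2-(2,2-dimethyl-1,3-dioxolan-4-yl)acetaldehyde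
Conditions: IBX, EtOAc, 75 °C
Reagents that add atoms: none
Why: IBX oxidation of the primary alcohol to the aldehyde; the acetonide stereocentre is not involved.

Step 11
Reactants: 11 7-bromo-4-hydroxy-2-methoxy-6-methyltropone; 18 (S)-2-(2,2-dimethyl-1,3-dioxolan-4-yl)acetaldehyde
Product: 20 7-bromo-5-{2-[(4S)-2,2-dimethyl-1,3-dioxolan-4-yl]ethyl}-4-hydroxy-2-methoxy-6-methyltropone, via quinone methide 19 (not isolated)
Conditions: 18 (1.5 equiv), Hantzsch ester (1.2 equiv), L-proline (20 mol%), CH2Cl2, rt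
Reagents that add atoms: none
Why: Proposed new method: proline-mediated Knoevenagel condensation of the aldehyde at C5 of 11 (the only free terminus, C7 being brominated) should give the tropone quinone methide 19, which the Hantzsch ester reduces at its exocyclic carbon with re-aromatisation; the closest known reactions are the three-component organocatalytic reductive alkylation of cyclic 1,3-diones and 4-hydroxycoumarins and the hydroxymethylation and Mannich reactions of tropolones.

Step 12
Reactants: 20 7-bromo-5-{2-[(4S)-2,2-dimethyl-1,3-dioxolan-4-yl]ethyl}-4-hydroxy-2-methoxy-6-methyltropone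
Product: 22 5-[(3S)-3,4-dihydroxybutyl]-4-hydroxy-2-methoxy-6-methyltropone, via debrominated acetonide 21 (not isolated)
Conditions: H2 (1 atm, stopped after 1 equiv), 5% Pd/C, NaOAc, MeOH, rt; filter; then TsOH·H2O (cat.), MeOH, rt
Reagents that add atoms: none
Why: Hydrogenolysis removes the blocking bromine as in step 8 and acid-catalysed transacetalisation in methanol frees the 1,2-diol; the carbinol stereocentre is not touched.

Step 13
Reactants: 22 5-[(3S)-3,4-dihydroxybutyl]-4-hydroxy-2-methoxy-6-methyltropone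
Product: 23 5-[(3S)-4-(tert-butyldimethylsilyloxy)-3-hydroxybutyl]-4-hydroxy-2-methoxy-6-methyltropone
Conditions: TBSCl (1.1 equiv), imidazole, DMF, 0 °C; methanolic work-up
Reagents that add atoms: tert-butyldimethylsilyl chloride, CC(C)(C)[Si](C)(C)Cl
Why: The primary hydroxyl is silylated faster than the secondary one for steric reasons (selective silyl ether formation), and any silyl group on the acidic tropone hydroxyl is lost on methanolic work-up.

Step 14
Reactants: 23 5-[(3S)-4-(tert-butyldimethylsilyloxy)-3-hydroxybutyl]-4-hydroxy-2-methoxy-6-methyltropone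
Product: 24 (2R)-2-[(tert-butyldimethylsilyloxy)methyl]-8-methoxy-5-methyl-3,4-dihydrocyclohepta[b]pyran-7(2H)-one
Conditions: PPh3, DIAD, THF (0.02 M), 0 °C → rt
Reagents that add atoms: none
Why: Intramolecular Mitsunobu etherification: the acidic C4 hydroxyl (a vinylogous acid) displaces the activated secondary alcohol in a 6-exo-tet SN2 reaction with inversion, so the (S)-carbinol gives the (R)-configured C2'.

Step 15
Reactants: 24 (2R)-2-[(tert-butyldimethylsilyloxy)methyl]-8-methoxy-5-methyl-3,4-dihydrocyclohepta[b]pyran-7(2H)-one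
Product: 25 (2R)-2-(hydroxymethyl)-8-methoxy-5-methyl-3,4-dihydrocyclohepta[b]pyran-7(2H)-one
Conditions: TBAF, THF, 0 °C
Reagents that add atoms: none
Why: Fluoride cleaves the silyl ether (desilylation); nothing else in 24 is fluoride-labile.

Step 16
Reactants: 25 (2R)-2-(hydroxymethyl)-8-methoxy-5-methyl-3,4-dihydrocyclohepta[b]pyran-7(2H)-one
Product: 27 (2E)-3-[(2R)-8-methoxy-5-methyl-7-oxo-2,3,4,7-tetrahydrocyclohepta[b]pyran-2-yl]prop-2-enal, via aldehyde 26 (not isolated)
Conditions: IBX, DMSO, rt; then Ph3P=CHCHO, rt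
Reagents that add atoms: (triphenylphosphoranylidene)acetaldehyde, O=CC=P(c1ccccc1)(c1ccccc1)c1ccccc1
Why: IBX oxidation to the α-alkoxy aldehyde and Wittig reaction with the stabilised ylide in the same flask should give the (E)-enal without exposing the epimerisable aldehyde to base.

Step 17
Reactants: 27 (2E)-3-[(2R)-8-methoxy-5-methyl-7-oxo-2,3,4,7-tetrahydrocyclohepta[b]pyran-2-yl]prop-2-enal
Product: 28 (2R)-8-methoxy-5-methyl-2-[(1E,3E)-4-(4,4,5,5-tetramethyl-1,3,2-dioxaborolan-2-yl)buta-1,3-dien-1-yl]-3,4-dihydrocyclohepta[b]pyran-7(2H)-one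
Conditions: Cl2CHB(pin), CrCl2, LiI, THF, rt
Reagents that add atoms: 2-(dichloromethyl)-4,4,5,5-tetramethyl-1,3,2-dioxaborolane, ClC(Cl)B1OC(C)(C)C(C)(C)O1
Why: Takai–Utimoto olefination with the chromium carbenoid from the dihalomethylboronate converts the aldehyde into the (E)-alkenylboronate under neutral conditions, which spares C2' (γ to the enal carbonyl).

Step 18
Reactants: 28 (2R)-8-methoxy-5-methyl-2-[(1E,3E)-4-(4,4,5,5-tetramethyl-1,3,2-dioxaborolan-2-yl)buta-1,3-dien-1-yl]-3,4-dihydrocyclohepta[b]pyran-7(2H)-one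
Product: 29 potassium trifluoro{(1E,3E)-4-[(2R)-8-methoxy-5-methyl-7-oxo-2,3,4,7-tetrahydrocyclohepta[b]pyran-2-yl]buta-1,3-dien-1-yl}borate
Conditions: KHF2 (aq.), MeOH, rt
Reagents that add atoms: potassium hydrogen difluoride, [K+].F[H-]F
Why: Exchange of pinacol for fluoride with KHF2 gives the crystalline trifluoroborate salt.

Step 19
Reactants: 16 (3R)-8-methoxy-3,5-dimethyl-7-oxo-2,3,4,7-tetrahydrocyclohepta[b]pyran-2-yl acetate; 29 potassium trifluoro{(1E,3E)-4-[(2R)-8-methoxy-5-methyl-7-oxo-2,3,4,7-tetrahydrocyclohepta[b]pyran-2-yl]buta-1,3-dien-1-yl}borate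
Product: 30 (2R,3R)-8-methoxy-2-{(1E,3E)-4-[(2R)-8-methoxy-5-methyl-7-oxo-2,3,4,7-tetrahydrocyclohepta[b]pyran-2-yl]buta-1,3-dien-1-yl}-3,5-dimethyl-3,4-dihydrocyclohepta[b]pyran-7(2H)-one
Conditions: BF3·OEt2 (3 equiv), CH2Cl2/MeCN, −40 → −10 °C
Reagents that add atoms: none
Why: BF3 ionises the lactol acetate to the cyclic oxocarbenium ion and the alkenylboron species adds through its boron-bearing carbon with loss of the boron group and retention of the (E,E)-geometry (addition of an alkenyl trifluoroborate to an acetal-derived oxocarbenium ion); the bulky nucleophile should enter anti to the C3 methyl group (attack on the half-chair with pseudoaxial methyl), giving the 2,3-trans (2R) product.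

Step 20
Reactants: 30 (2R,3R)-8-methoxy-2-{(1E,3E)-4-[(2R)-8-methoxy-5-methyl-7-oxo-2,3,4,7-tetrahydrocyclohepta[b]pyran-2-yl]buta-1,3-dien-1-yl}-3,5-dimethyl-3,4-dihydrocyclohepta[b]pyran-7(2H)-one
Product: 31 (2R,3R)-8-hydroxy-2-{(1E,3E)-4-[(2R)-8-hydroxy-5-methyl-7-oxo-2,3,4,7-tetrahydrocyclohepta[b]pyran-2-yl]buta-1,3-dien-1-yl}-3,5-dimethyl-3,4-dihydrocyclohepta[b]pyran-7(2H)-one (CNP0332980.1)
Conditions: LiOH·H2O (excess), THF/H2O, 50 °C; then AcOH to pH 5–6
Reagents that add atoms: lithium hydroxide, [Li+].[OH-]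
Why: Tropolone methyl ethers behave as vinylogous esters and are cleaved by aqueous hydroxide through addition–elimination at the methoxy-bearing carbon next to the carbonyl, conditions that should leave the dienylic ethers and the three stereocentres alone.

**Compound list**
1 | 3-hydroxy-4H-pyran-4-one (pyromeconic acid) | O=C1C=COC=C1O | starting material
2 | 3-hydroxy-4-methoxypyrylium trifluoromethanesulfonate | COc1cc[o+]cc1O.[O-]S(=O)(=O)C(F)(F)F | intermediate
3 | tert-butyl but-2-ynoate | CC#CC(=O)OC(C)(C)C | starting material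
4 | 4-methoxypyrylium-3-olate (oxidopyrylium ylide) | COc1cc[o+]cc1[O-] | intermediate
5 | tert-butyl 3-methoxy-7-methyl-2-oxo-8-oxabicyclo[3.2.1]octa-3,6-diene-6-carboxylate (racemic) | CC(C)(C)OC(=O)C1=C(C)C2OC1C=C(OC)C2=O | intermediate
6 | tert-butyl 7-hydroxy-5-methoxy-2-methyl-4-oxocyclohepta-1,5-diene-1-carboxylate (racemic) | CC(C)(C)OC(=O)C1=C(C)CC(=O)C(OC)=CC1O | intermediate
7 | tert-butyl 5-methoxy-2-methyl-4,7-dioxocyclohepta-1,5-diene-1-carboxylate | CC(C)(C)OC(=O)C1=C(C)CC(=O)C(OC)=CC1=O | intermediate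
8 | tert-butyl 4-hydroxy-2-methoxy-6-methyltropone-5-carboxylate | CC(C)(C)OC(=O)c1c(O)cc(OC)c(=O)cc1C | intermediate
9 | tert-butyl 7-bromo-4-hydroxy-2-methoxy-6-methyltropone-5-carboxylate | CC(C)(C)OC(=O)c1c(O)cc(OC)c(=O)c(Br)c1C | intermediate
10 | 7-bromo-4-hydroxy-2-methoxy-6-methyltropone-5-carboxylic acid | OC(=O)c1c(O)cc(OC)c(=O)c(Br)c1C | intermediate
11 | 7-bromo-4-hydroxy-2-methoxy-6-methyltropone (in equilibrium with its 1-hydroxy-4-oxo tautomer) | Cc1cc(O)cc(OC)c(=O)c1Br | intermediate
12 | methacrolein | C=C(C)C=O | starting material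
13 | (2R)-3-(7-bromo-4-hydroxy-2-methoxy-6-methyltropon-5-yl)-2-methylpropanal | Cc1c(Br)c(=O)c(OC)cc(O)c1C[C@@H](C)C=O | intermediate
14 | (3R)-6-bromo-2-hydroxy-8-methoxy-3,5-dimethyl-3,4-dihydrocyclohepta[b]pyran-7(2H)-one (C2 epimers) | Cc1c(Br)c(=O)c(OC)cc2c1C[C@@H](C)C(O)O2 | intermediate
15 | (3R)-2-hydroxy-8-methoxy-3,5-dimethyl-3,4-dihydrocyclohepta[b]pyran-7(2H)-one (C2 epimers) | Cc1cc(=O)c(OC)cc2c1C[C@@H](C)C(O)O2 | intermediate
16 | (3R)-8-methoxy-3,5-dimethyl-7-oxo-2,3,4,7-tetrahydrocyclohepta[b]pyran-2-yl acetate (C2 epimers) | Cc1cc(=O)c(OC)cc2c1C[C@@H](C)C(OC(C)=O)O2 | intermediate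
17 | (S)-2-(2,2-dimethyl-1,3-dioxolan-4-yl)ethanol (1,2-acetonide of (S)-butane-1,2,4-triol) | CC1(C)OC[C@H](CCO)O1 | starting material
18 | (S)-2-(2,2-dimethyl-1,3-dioxolan-4-yl)acetaldehyde | CC1(C)OC[C@H](CC=O)O1 | intermediate
19 | 7-bromo-5-{2-[(4S)-2,2-dimethyl-1,3-dioxolan-4-yl]ethylidene}-2-methoxy-6-methylcyclohepta-2,6-diene-1,4-dione | O=C1C=C(OC)C(=O)C(Br)=C(C)C1=CC[C@H]2COC(C)(C)O2 | intermediate
20 | 7-bromo-5-{2-[(4S)-2,2-dimethyl-1,3-dioxolan-4-yl]ethyl}-4-hydroxy-2-methoxy-6-methyltropone | Cc1c(Br)c(=O)c(OC)cc(O)c1CC[C@H]1COC(C)(C)O1 | intermediate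
21 | 5-{2-[(4S)-2,2-dimethyl-1,3-dioxolan-4-yl]ethyl}-4-hydroxy-2-methoxy-6-methyltropone | Cc1cc(=O)c(OC)cc(O)c1CC[C@H]1COC(C)(C)O1 | intermediate
22 | 5-[(3S)-3,4-dihydroxybutyl]-4-hydroxy-2-methoxy-6-methyltropone | Cc1cc(=O)c(OC)cc(O)c1CC[C@H](O)CO | intermediate
23 | 5-[(3S)-4-(tert-butyldimethylsilyloxy)-3-hydroxybutyl]-4-hydroxy-2-methoxy-6-methyltropone | Cc1cc(=O)c(OC)cc(O)c1CC[C@H](O)CO[Si](C)(C)C(C)(C)C | intermediate
24 | (2R)-2-[(tert-butyldimethylsilyloxy)methyl]-8-methoxy-5-methyl-3,4-dihydrocyclohepta[b]pyran-7(2H)-one | Cc1cc(=O)c(OC)cc2O[C@@H](CO[Si](C)(C)C(C)(C)C)CCc12 | intermediate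
25 | (2R)-2-(hydroxymethyl)-8-methoxy-5-methyl-3,4-dihydrocyclohepta[b]pyran-7(2H)-one | Cc1cc(=O)c(OC)cc2O[C@@H](CO)CCc12 | intermediate
26 | (2R)-8-methoxy-5-methyl-7-oxo-2,3,4,7-tetrahydrocyclohepta[b]pyran-2-carbaldehyde | Cc1cc(=O)c(OC)cc2O[C@@H](C=O)CCc12 | intermediate
27 | (2E)-3-[(2R)-8-methoxy-5-methyl-7-oxo-2,3,4,7-tetrahydrocyclohepta[b]pyran-2-yl]prop-2-enal | Cc1cc(=O)c(OC)cc2O[C@@H](/C=C/C=O)CCc12 | intermediate
28 | (2R)-8-methoxy-5-methyl-2-[(1E,3E)-4-(4,4,5,5-tetramethyl-1,3,2-dioxaborolan-2-yl)buta-1,3-dien-1-yl]-3,4-dihydrocyclohepta[b]pyran-7(2H)-one | Cc1cc(=O)c(OC)cc2O[C@@H](/C=C/C=C/B3OC(C)(C)C(C)(C)O3)CCc12 | intermediate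
29 | potassium trifluoro{(1E,3E)-4-[(2R)-8-methoxy-5-methyl-7-oxo-2,3,4,7-tetrahydrocyclohepta[b]pyran-2-yl]buta-1,3-dien-1-yl}borate | Cc1cc(=O)c(OC)cc2O[C@@H](/C=C/C=C/[B-](F)(F)F)CCc12.[K+] | intermediate
30 | bis(methyl ether) of the target: (2R,3R)-8-methoxy-2-{(1E,3E)-4-[(2R)-8-methoxy-5-methyl-7-oxo-2,3,4,7-tetrahydrocyclohepta[b]pyran-2-yl]buta-1,3-dien-1-yl}-3,5-dimethyl-3,4-dihydrocyclohepta[b]pyran-7(2H)-one | Cc1cc(=O)c(OC)cc2c1C[C@@H](C)[C@H](/C=C/C=C/[C@H]1CCc3c(C)cc(=O)c(OC)cc3O1)O2 | intermediate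
31 | CNP0332980.1, (2R,3R)-8-hydroxy-2-{(1E,3E)-4-[(2R)-8-hydroxy-5-methyl-7-oxo-2,3,4,7-tetrahydrocyclohepta[b]pyran-2-yl]buta-1,3-dien-1-yl}-3,5-dimethyl-3,4-dihydrocyclohepta[b]pyran-7(2H)-one | Cc1cc(=O)c(O)cc2c1C[C@@H](C)[C@H](/C=C/C=C/[C@H]1CCc3c(C)cc(=O)c(O)cc3O1)O2 | target

**Step count and risks**

Total steps: 20. Longest linear sequence: 16 steps (steps 1–6 and 11–20); the left branch (steps 7–9) and step 10 are side branches.

Steps most likely to fail:

1. Step 7 (Proposed new method). Conjugate addition at the doubly flanked C5 may be slower than polymerisation of methacrolein or than attack of the primary amine on the 2-bromo- or 2-methoxytropone (loss of catalyst). The enamine protonation may show poor facial control, and C3 may epimerise through the open aldehyde. Fallback with known chemistry, setting out from 11: a Mannich reaction (Me2NH, aqueous CH2O) at C5 gives the Mannich base F1, and MeI converts it into the trimethylammonium iodide F2. The lithium azaenolate of the RAMP hydrazone of propanal (2.2 equiv) releases trimethylamine from F2 and is alkylated by the resulting tropone quinone methide. This gives the alkylated hydrazone F3, with the 2R centre set by the auxiliary (SAMP/RAMP hydrazone alkylation). Hydrolysis with aqueous oxalic acid frees aldehyde 13, which closes to lactol 14, where the route is rejoined.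

2. Step 11 (Proposed new method). The condensation at the hindered C5 may stall, the aldehyde may lose its β-oxygen by enamine-mediated elimination, or the quinone methide may be intercepted by a second molecule of 11 before hydride transfer. Fallback with known chemistry, setting out from 11: hydroxymethylation (aqueous CH2O, NaOH) gives the C5 hydroxymethyl compound F4, and PPh3·HBr converts it into the phosphonium bromide F5. A Wittig reaction with (R)-2,2-dimethyl-1,3-dioxolane-4-carbaldehyde (K2CO3) gives alkene F6 (either geometry). Under the conditions of step 12 the alkene is saturated, the bromine removed and the acetonide cleaved, which returns to 22.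

3. Step 19. Capture of the hindered 3-methyl oxocarbenium ion may be slower than Lewis-acid ionisation of the dienylic C2'–O bond of 29 (and of the C2–O bond of 30), with erosion of the C2' and C2 configuration and leakage to the 2,3-cis isomer. Fallback, setting out from 15 and from aldehyde 26: oxidation of 15 (Ag2CO3 on Celite) gives lactone F7, and ethynylmagnesium bromide at −78 °C adds to the lactone carbonyl to give hemiketal F8. Et3SiH/BF3·OEt2 delivers hydride axially to the oxocarbenium ion, placing the ethynyl group equatorial and trans to the methyl (alkyne F9). Palladium-catalysed hydrostannation (Bu3SnH, PdCl2(PPh3)2) gives the (E)-vinylstannane F10. Aldehyde 26 (made from 25 as in step 16) is converted with CHI3/CrCl2 (Takai olefination) into the (E)-vinyl iodide F11. Stille coupling of F10 with F11 (Pd2(dba)3, AsPh3, CuI) under neutral conditions gives 30.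

Further compounds
F1 | step 7 | 7-bromo-5-[(dimethylamino)methyl]-4-hydroxy-2-methoxy-6-methyltropone | Cc1c(Br)c(=O)c(OC)cc(O)c1CN(C)C
F2 | step 7 | [(7-bromo-4-hydroxy-2-methoxy-6-methyltropon-5-yl)methyl]trimethylammonium iodide | Cc1c(Br)c(=O)c(OC)cc(O)c1C[N+](C)(C)C.[I-]
F3 | step 7 | RAMP hydrazone of (2R)-3-(7-bromo-4-hydroxy-2-methoxy-6-methyltropon-5-yl)-2-methylpropanal | Cc1c(Br)c(=O)c(OC)cc(O)c1C[C@@H](C)/C=N/N1CCC[C@@H]1COC
F4 | step 11 | 7-bromo-4-hydroxy-5-(hydroxymethyl)-2-methoxy-6-methyltropone | Cc1c(Br)c(=O)c(OC)cc(O)c1CO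
F5 | step 11 | [(7-bromo-4-hydroxy-2-methoxy-6-methyltropon-5-yl)methyl]triphenylphosphonium bromide | Cc1c(Br)c(=O)c(OC)cc(O)c1C[P+](c1ccccc1)(c1ccccc1)c1ccccc1.[Br-]
F6 | step 11 | 7-bromo-5-{2-[(4S)-2,2-dimethyl-1,3-dioxolan-4-yl]ethenyl}-4-hydroxy-2-methoxy-6-methyltropone | Cc1c(Br)c(=O)c(OC)cc(O)c1C=C[C@H]1COC(C)(C)O1
F7 | step 19 | (3R)-8-methoxy-3,5-dimethyl-3,4-dihydrocyclohepta[b]pyran-2,7-dione | Cc1cc(=O)c(OC)cc2OC(=O)[C@H](C)Cc12
F8 | step 19 | (3R)-2-ethynyl-2-hydroxy-8-methoxy-3,5-dimethyl-3,4-dihydrocyclohepta[b]pyran-7(2H)-one | Cc1cc(=O)c(OC)cc2OC(O)(C#C)[C@H](C)Cc12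
F9 | step 19 | (2R,3R)-2-ethynyl-8-methoxy-3,5-dimethyl-3,4-dihydrocyclohepta[b]pyran-7(2H)-one | Cc1cc(=O)c(OC)cc2c1C[C@@H](C)[C@H](C#C)O2
F10 | step 19 | (2R,3R)-8-methoxy-3,5-dimethyl-2-[(E)-2-(tributylstannyl)ethenyl]-3,4-dihydrocyclohepta[b]pyran-7(2H)-one | Cc1cc(=O)c(OC)cc2c1C[C@@H](C)[C@H](/C=C/[Sn](CCCC)(CCCC)CCCC)O2
F11 | step 19 | (2R)-2-[(E)-2-iodoethenyl]-8-methoxy-5-methyl-3,4-dihydrocyclohepta[b]pyran-7(2H)-one | Cc1cc(=O)c(OC)cc2O[C@@H](/C=C/I)CCc12
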